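## The problem

Target 26 is a cis-fused 4a,5,8,8a-tetrahydronaphthalen-1(4H)-one. Ring A is a cyclohexene (C6=C7) with hexadecyl on C6 and methyl esters on C5 and C8; ring B is a 2-methoxycarbonyl-3-hexadecylcyclohex-2-enone; the rings share C4a–C8a. Four contiguous stereocentres (C5, C4a, C8a, C8) must be set: H4a, H8a and H8 lie on one face and H5 on the other, so the C8 ester is cis to its ring-B neighbour C1 while the C5 ester is trans to C4. This mixed pattern cannot come from treating C5 and C8 alike: a reagent that reaches both from the open face gives the C5 epimer, and equilibration would drift at C8 and at C8a (α to the ketone, prone to go trans-fused). The two ring-fusion centres can control the others (C8 through the bulk on C8a, C5 through a group carried on the C4 arm), so they should be set first and together. Sensitive features are the two β,γ-unsaturated esters (base moves C6=C7 into conjugation), the enolisable C8a–H, the doubly activated C2=C3 alkene (best made last) and any free hydroxyl γ or δ to an ester (lactonisation). The two C16 chains offer no handles and must arrive with the building blocks. The enabling feature is that C4a–C8a joins the ends of C4a=C5–C6=C7–C8=C8a, a hexatriene whose inner carbons already carry both ring-A esters and the C6 chain and whose outward terminal substituents (C4, C1) become the cis fusion on disrotatory closure.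

## Retrosynthesis

**C2=C3 (ring B).** Target 26 is opened at the tetrasubstituted alkene to diketone 24, the forward reaction being an intramolecular Knoevenagel condensation of the β-keto ester carbon C2 onto a C3 ketone. Against closing C2–C3 by adding the keto ester to an internal alkyne (an exo-dig mode that is poor for non-terminal alkynes and needs a later alkene shift), the condensation gives the conjugated alkene directly under near-neutral conditions. Diketone 24 comes from diol 23 by oxidation, so C1 and C3 can serve as carbinol control elements that are erased at the end. The forward step must not enolise C8a or move C6=C7.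

**C5–H and C8–H.** Diol 23 (via its C1 silyl ether 22) is traced to diene diester 21 by removing the two hydrogens: the forward reaction is a two-electron 1,4-reduction of the C5=C6–C7=C8 diester. H8 must enter anti to the C1 arm (open face) and H5 syn to the C4 arm (hindered face). For that reason 21 carries a free C3 hydroxyl as an internal proton donor for C5 and a silylated C1 oxygen, which must not donate to C8. Compound 21 comes from 20 by selective cleavage of the C3 silyl ether.

**C4a–C8a (ring A).** Cyclohexadiene 20 is opened to acyclic triene 19. A cycloaddition across C4a–C5 and C8–C8a would need a diene with an inward ester and a quinoid dienophile; the electrocyclization needs only alkene geometry, which cross-coupling delivers. The precursor is acyclic with two carbinol stereocentres. The forward step must keep all three alkene geometries and choose one face through C1.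

**C5–C6 and C7–C8.** Triene 19 is cut into iodoenoate 15 and dienyl boronate 18, and 18 into iodoenoate 8 and the cis-diboryl alkene 17, itself from alkyne 16. The diboration fixes the central alkene with C5 and C8 cis and the hexadecyl on C6; the terminal C–B bond couples first, so the order of the two couplings defines the regiochemistry. The second coupling joins two fully substituted sp2 carbons and is the demanding one.

**Iodoenoate 8.** The (E)-2-iodoenoate (arm cis to ester) comes from stannane 7 and ynoate 6 by syn-hydrostannation and iodination; 6 from terminal alkyne 5 by base-free carbonylation; 5 from carbinol 4, made from ynal 1 and silyl ketene acetal 2 by a catalytic asymmetric acetate aldol that sets C1.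

**Iodoenoate 15.** In the same way 15 comes from stannane 14 and ynoate 13; 13 from silyl ether 12 and homopropargylic alcohol 11; 11 from epoxide 10, resolved from racemic 9. The C3 carbinol replaces an alkynyl arm because it supplies both the later ketone and the internal proton donor.

## Roads not taken

**Alternative 1:** The cut is C4–C4a. A primary C4 radical, released by reductive decarboxylation (cathodic or photoredox) of redox-active ester A2, would add 6-exo to C4a of a ring-A dienoate; the C5 radical is then reduced and protonated to give A1, the 2,3-dihydro form of 26. Merits: radical conjugate additions tolerate esters and the ketone, the short tether enforces cis fusion relative to C8a, and no oxygen protecting group is needed. Weak points: ring A with C8 and C8a must already exist, so the step solves the easier ring; the C5 radical is allylic, so hydrogen can enter at C7 or at C5 from either face; C2 and C3 are made as stereocentres only to be removed by a dehydrogenation beside two epimerisable esters; A2 is itself a long linear target. On the ring fusion this road is the safer one, since cis closure is enforced and not chosen by an allylic stereocentre. The chosen plan sets against it that one step makes ring A and both fusion centres from three simple pieces, and ring B needs no late dehydrogenation.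

**Alternative 2:** The cut is threefold: C4a–C8a, C5–C6 and C7–C8. A zerovalent nickel–phosphine catalyst would couple the two β-carbons of tethered bis-enoate A4, insert alkyne 16 and reductively eliminate to give bicycle A3. Merits: both rings and three bonds form in one step, C6=C7 appears at the right oxidation level, and no diene reduction (hence no C5/C8 protonation problem) is needed; on step count and on this point the road is better than the chosen one. Weak points: the nickelacycle has two nearly equivalent Ni–C bonds, so nothing clearly places the hexadecyl of 16 on C6 rather than C7; enoates are weaker partners than enones and 16 can trimerise; fusion and C5/C8 geometry follow the metallacycle, not a design element; A3 lacks the C2 ester and has C1 as a silyl ether, so an enone α-acylation and an oxidation remain. The chosen plan sets against it that every substituent position is fixed by construction and the C2 ester is present from the first step.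

**Alternative 3:** The cut is C4a–C5 and C6=C7. A chiral primary amine salt would activate enone A6 as an iminium ion; β-keto ester A7 adds through C5 to C4a and the methyl ketone condenses on the C6 ketone, giving ring-A enone A5. Merits: catalyst-controlled absolute configuration from two trivial pieces is firmer than the allylic induction used here, and the trans C4a/C5 relation, which the chosen plan has to engineer, arises by itself. Weak points: A5 holds only C4a and C5; C8 is a ketone and C8a a methylene, so the C8 ester, the C1 branch on C8a (cis to C4) and all of ring B remain, each needing stereocontrol beside an epimerisable ester; turning the C8 ketone into an ester passes through a dienoate and back to a reduction problem; the ring-fusion bond is not addressed. The chosen plan sets against it that after its key step every carbon of 26 and both fusion centres are in place, with four steps left.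

Key step: step 15

Assumption: closure anti to the C1 silyloxy group is taken as the preferred sense; if the opposite sense prevails, the other ligand enantiomer in step 1 corrects it, since C1 is oxidised in step 19.
Assumption: the 4S carbinol (C3) is chosen because it is the matched series for the lactone fallback of step 15; either antipode is available from step 6 and C3 is oxidised in step 19.

## Route

Step 1
Reactants: 1 3-(trimethylsilyl)prop-2-ynal; 2 1-methoxy-1-(trimethylsilyloxy)ethene
Product: 4 methyl (3R)-3-hydroxypent-4-ynoate, via bis-silyl aldol adduct 3 (not isolated)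
Conditions: Ti(OiPr)4 (2 mol%), Carreira binaphthyl Schiff-base ligand (enantiomer giving 3R), 3,5-di-tert-butylsalicylic acid, Et2O, −10 °C; then K2CO3, MeOH, 0 °C
Reagents that add atoms: none
Why: Catalytic asymmetric Mukaiyama acetate aldol addition to an ynal; the chiral titanium complex selects the aldehyde face and sets C1 (3R). Carbonate in methanol then removes both the O- and the C-bound trimethylsilyl groups.

Step 2
Reactants: 4 methyl (3R)-3-hydroxypent-4-ynoate
Product: 5 methyl (3R)-3-[(tert-butyldimethylsilyl)oxy]pent-4-ynoate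
Conditions: TBSCl, imidazole, DMF, rt
Reagents that add atoms: tert-butyldimethylsilyl chloride, CC(C)(C)[Si](C)(C)Cl
Why: Standard silylation of a secondary propargylic alcohol; the silyl ether later supplies the bulk that biases the key step and blocks C1–OH from acting as a proton donor.

Step 3
Reactants: 5 methyl (3R)-3-[(tert-butyldimethylsilyl)oxy]pent-4-ynoate
Product: 6 dimethyl (4R)-4-[(tert-butyldimethylsilyl)oxy]hex-2-ynedioate
Conditions: PdCl2 (5 mol%), CuCl2, NaOAc, CO (1 atm), MeOH, rt
Reagents that add atoms: carbon monoxide, [C-]#[O+]; methanol, CO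
Why: Tsuji oxidative methoxycarbonylation of a terminal alkyne; it avoids a strong base, which would attack the ester or eliminate the β-silyloxy group.

Step 4
Reactants: 6 dimethyl (4R)-4-[(tert-butyldimethylsilyl)oxy]hex-2-ynedioate
Product: 7 dimethyl (2E,4R)-4-[(tert-butyldimethylsilyl)oxy]-2-(tributylstannyl)hex-2-enedioate
Conditions: Bu3SnH, Pd(PPh3)4 (2 mol%), THF, 0 °C
Reagents that add atoms: tributyltin hydride, CCCC[SnH](CCCC)CCCC
Why: Palladium-catalysed syn-hydrostannation of an ynoate puts tin on the α-carbon and hydrogen on the β-carbon, so the carbinol arm ends cis to the ester (the outward geometry needed at C8=C8a).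

Step 5
Reactants: 7 dimethyl (2E,4R)-4-[(tert-butyldimethylsilyl)oxy]-2-(tributylstannyl)hex-2-enedioate
Product: 8 dimethyl (2E,4R)-4-[(tert-butyldimethylsilyl)oxy]-2-iodohex-2-enedioate
Conditions: I2, CH2Cl2, 0 °C, dark
Reagents that add atoms: iodine, II
Why: Iododestannylation of an alkenylstannane proceeds with retention of alkene geometry; exclusion of light limits E/Z drift of the α-iodoenoate.

Step 6
Reactants: 9 rac-2-hexadecyloxirane
Product: 10 (2S)-2-hexadecyloxirane
Conditions: (S,S)-(salen)Co(OAc) (0.5 mol%), H2O (0.55 equiv), THF, 0 °C to rt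
Reagents that add atoms: none
Why: Jacobsen hydrolytic kinetic resolution of a terminal epoxide; the catalyst hydrolyses the R enantiomer and leaves the S epoxide, which fixes C3.

Step 7
Reactants: 10 (2S)-2-hexadecyloxirane
Product: 11 (4S)-icos-1-yn-4-ol
Conditions: lithium acetylide–ethylenediamine, DMSO, rt
Reagents that add atoms: lithium acetylide–ethylenediamine complex, [Li+].[C-]#C.NCCN
Why: SN2 opening of a terminal epoxide at the CH2 carbon by acetylide; the carbinol centre is not touched.

Step 8
Reactants: 11 (4S)-icos-1-yn-4-ol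
Product: 12 triethyl{[(4S)-icos-1-yn-4-yl]oxy}silane
Conditions: TESCl, imidazole, CH2Cl2, 0 °C
Reagents that add atoms: chlorotriethylsilane, CC[Si](Cl)(CC)CC
Why: Silylation; the triethylsilyl ether is chosen because it can later be removed in the presence of the tert-butyldimethylsilyl ether, and it prevents lactonisation onto the cis ester.

Step 9
Reactants: 12 triethyl{[(4S)-icos-1-yn-4-yl]oxy}silane
Product: 13 methyl (5S)-5-[(triethylsilyl)oxy]henicos-2-ynoate
Conditions: n-BuLi, THF, −78 °C; ClCO2Me, −78 to 0 °C
Reagents that add atoms: methyl chloroformate, COC(=O)Cl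
Why: Acylation of a lithium acetylide with a chloroformate; no other acidic site is present.

Step 10
Reactants: 13 methyl (5S)-5-[(triethylsilyl)oxy]henicos-2-ynoate
Product: 14 methyl (2E,5S)-2-(tributylstannyl)-5-[(triethylsilyl)oxy]henicos-2-enoate
Conditions: Bu3SnH, Pd(PPh3)4 (2 mol%), THF, 0 °C
Reagents that add atoms: tributyltin hydride, CCCC[SnH](CCCC)CCCC
Why: Palladium-catalysed syn-hydrostannation of an ynoate, α-stannyl regiochemistry, C4 cis to the ester as needed at C4a=C5.

Step 11
Reactants: 14 methyl (2E,5S)-2-(tributylstannyl)-5-[(triethylsilyl)oxy]henicos-2-enoate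
Product: 15 methyl (2E,5S)-2-iodo-5-[(triethylsilyl)oxy]henicos-2-enoate
Conditions: I2, CH2Cl2, 0 °C, dark
Reagents that add atoms: iodine, II
Why: Iododestannylation with retention of geometry.

Step 12
Reactants: 16 octadec-1-yne
Product: 17 (E)-1,2-bis(4,4,5,5-tetramethyl-1,3,2-dioxaborolan-2-yl)octadec-1-ene (the two boryl groups cis)
Conditions: B2pin2, Pt(PPh3)4 (3 mol%), DMF, 80 °C
Reagents that add atoms: bis(pinacolato)diboron, CC1(C)OB(OC1(C)C)B1OC(C)(C)C(C)(C)O1
Why: Platinum-catalysed syn-diboration of a terminal alkyne; the cis boron pair fixes C5 and C8 cis on C6=C7 and the hexadecyl on C6.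

Step 13
Reactants: 8 dimethyl (2E,4R)-4-[(tert-butyldimethylsilyl)oxy]-2-iodohex-2-enedioate; 17 (E)-1,2-bis(4,4,5,5-tetramethyl-1,3,2-dioxaborolan-2-yl)octadec-1-ene
Product: 18 dimethyl (2Z,4R)-4-[(tert-butyldimethylsilyl)oxy]-2-[(1E)-2-(4,4,5,5-tetramethyl-1,3,2-dioxaborolan-2-yl)octadec-1-en-1-yl]hex-2-enedioate
Conditions: PdCl2(dppf) (5 mol%), K3PO4 (aq), THF, rt
Reagents that add atoms: none
Why: Suzuki–Miyaura coupling; in 1,2-diboryl-1-alkenes the terminal C–B bond transmetalates faster than the internal one, so C7–C8 forms first. Both alkene geometries are retained.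

Step 14
Reactants: 18 dimethyl (2Z,4R)-4-[(tert-butyldimethylsilyl)oxy]-2-[(1E)-2-(4,4,5,5-tetramethyl-1,3,2-dioxaborolan-2-yl)octadec-1-en-1-yl]hex-2-enedioate; 15 methyl (2E,5S)-2-iodo-5-[(triethylsilyl)oxy]henicos-2-enoate
Product: 19 dimethyl (2Z,4R)-4-[(tert-butyldimethylsilyl)oxy]-2-[(1Z,3Z,6S)-2-hexadecyl-3-(methoxycarbonyl)-6-[(triethylsilyl)oxy]docosa-1,3-dien-1-yl]hex-2-enedioate
Conditions: Pd2(dba)3 (2.5 mol%), SPhos, K3PO4 (aq), THF, 40 °C, dark
Reagents that add atoms: none
Why: Second Suzuki–Miyaura coupling at the internal boronate forms C5–C6 with retention; a bulky electron-rich phosphine is used for the hindered pair. Any 20 formed already at this temperature is carried forward.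

Step 15
Reactants: 19 dimethyl (2Z,4R)-4-[(tert-butyldimethylsilyl)oxy]-2-[(1Z,3Z,6S)-2-hexadecyl-3-(methoxycarbonyl)-6-[(triethylsilyl)oxy]docosa-1,3-dien-1-yl]hex-2-enedioate
Product: 20 dimethyl (5S,6R)-5-[(1R)-1-[(tert-butyldimethylsilyl)oxy]-3-methoxy-3-oxopropyl]-2-hexadecyl-6-[(2S)-2-[(triethylsilyl)oxy]octadecyl]cyclohexa-1,3-diene-1,4-dicarboxylate
Conditions: toluene (0.01 M), BHT, 80 °C, dark
Reagents that add atoms: none
Why: Thermal 6π electrocyclization of a hexatriene; the closest known type is the closure of cross-coupled trienes carrying 2-acyl groups, which lower the barrier. The six π electrons of C4a=C5–C6=C7–C8=C8a reorganise in one step, forming the C4a–C8a σ bond and leaving the C5=C6–C7=C8 diene. Ring A closes as a six-membered carbocycle by the thermally allowed disrotatory motion of the two termini. Because C4 and C1 both point outward, disrotation turns them to the same face, so C4a and C8a are formed cis; this follows from the alkene geometries fixed in steps 4, 10 and 12. The absolute sense is controlled by C1: A(1,3) strain with the C8 ester holds the C1–H bond in the triene plane, and the new bond should form anti to the C1–O bond with the silyl group turned outward, which for 1R gives the 5S,6R product (8aS,4aR in target numbering). The C3 silyloxy centre is too remote to do more than reinforce or slightly erode this. The step needs geometric integrity (no E/Z leakage, no [1,5]-hydrogen shift) and face selectivity; the first is secured by the low temperature that the two ester groups allow, the second by the allylic stereocentre, and the two possible products are diastereomers and separable.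

Step 16
Reactants: 20 dimethyl (5S,6R)-5-[(1R)-1-[(tert-butyldimethylsilyl)oxy]-3-methoxy-3-oxopropyl]-2-hexadecyl-6-[(2S)-2-[(triethylsilyl)oxy]octadecyl]cyclohexa-1,3-diene-1,4-dicarboxylate
Product: 21 dimethyl (5S,6R)-5-[(1R)-1-[(tert-butyldimethylsilyl)oxy]-3-methoxy-3-oxopropyl]-2-hexadecyl-6-[(2S)-2-hydroxyoctadecyl]cyclohexa-1,3-diene-1,4-dicarboxylate
Conditions: PPTS (cat.), MeOH/CH2Cl2, 0 °C
Reagents that add atoms: none
Why: Mild acid methanolysis cleaves a secondary triethylsilyl ether while a secondary tert-butyldimethylsilyl ether survives; it frees the C3 hydroxyl only after C4a is sp3, when lactonisation onto the C5 ester is no longer pre-organised.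

Step 17
Reactants: 21 dimethyl (5S,6R)-5-[(1R)-1-[(tert-butyldimethylsilyl)oxy]-3-methoxy-3-oxopropyl]-2-hexadecyl-6-[(2S)-2-hydroxyoctadecyl]cyclohexa-1,3-diene-1,4-dicarboxylate
Product: 22 dimethyl (1S,4R,5S,6R)-5-[(1R)-1-[(tert-butyldimethylsilyl)oxy]-3-methoxy-3-oxopropyl]-2-hexadecyl-6-[(2S)-2-hydroxyoctadecyl]cyclohex-2-ene-1,4-dicarboxylate
Conditions: SmI2 (2.5 equiv), THF, −78 to −40 °C, no added proton donor; then AcOH/THF, −78 °C
Reagents that add atoms: none
Why: SmI2 reduction of a conjugated diene diester adds two electrons and two protons across C5/C8 (1,4-reduction) and leaves C6=C7. The free C3 hydroxyl, held on the arm face through C4, is the only proton source present and should hand its proton to C5 syn to C4 through a six-membered transfer (internal protonation of the kind known from dissolving-metal reductions of hydroxy enones); the surviving C8 enolate is protonated on quench from the open face, anti to the C1 arm. C4a and C8a are not touched.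

Step 18
Reactants: 22 dimethyl (1S,4R,5S,6R)-5-[(1R)-1-[(tert-butyldimethylsilyl)oxy]-3-methoxy-3-oxopropyl]-2-hexadecyl-6-[(2S)-2-hydroxyoctadecyl]cyclohex-2-ene-1,4-dicarboxylate
Product: 23 dimethyl (1S,4R,5S,6R)-2-hexadecyl-5-[(1R)-1-hydroxy-3-methoxy-3-oxopropyl]-6-[(2S)-2-hydroxyoctadecyl]cyclohex-2-ene-1,4-dicarboxylate
Conditions: HF·pyridine, pyridine, THF, 0 °C; used at once
Reagents that add atoms: none
Why: Buffered fluoride cleavage of the silyl ether without base, so that neither β-elimination at C1/C2 nor ester epimerisation can occur; the diol is oxidised immediately to forestall lactonisation.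

Step 19
Reactants: 23 dimethyl (1S,4R,5S,6R)-2-hexadecyl-5-[(1R)-1-hydroxy-3-methoxy-3-oxopropyl]-6-[(2S)-2-hydroxyoctadecyl]cyclohex-2-ene-1,4-dicarboxylate
Product: 26 trimethyl (4aR,5S,8R,8aS)-3,6-dihexadecyl-1-oxo-1,4,4a,5,8,8a-hexahydronaphthalene-2,5,8-tricarboxylate, via diketone 24 (not isolated), via aldol adduct 25 (not isolated)
Conditions: Dess–Martin periodinane, NaHCO3, CH2Cl2, 0 °C to rt; filter; then piperidine (cat.), AcOH (cat.), 4 Å MS, CH2Cl2, rt
Reagents that add atoms: none
Why: Dess–Martin oxidation converts both carbinols to ketones (β-keto ester at C1, ketone at C3) and removes the two auxiliary stereocentres. Intramolecular Knoevenagel condensation then joins the most acidic carbon, C2, to the C3 ketone in a six-membered ring and loses water through the C2 enolate, giving the conjugated C2=C3 alkene directly. The conditions are too mild to enolise C8a or to shift C6=C7.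

## Compound list

1 | 3-(trimethylsilyl)prop-2-ynal | C[Si](C)(C)C#CC=O | starting material
2 | 1-methoxy-1-(trimethylsilyloxy)ethene | COC(=C)O[Si](C)(C)C | starting material
3 | methyl (3R)-3-(trimethylsilyloxy)-5-(trimethylsilyl)pent-4-ynoate | COC(=O)C[C@@H](O[Si](C)(C)C)C#C[Si](C)(C)C | intermediate
4 | methyl (3R)-3-hydroxypent-4-ynoate | COC(=O)C[C@@H](O)C#C | intermediate
5 | methyl (3R)-3-[(tert-butyldimethylsilyl)oxy]pent-4-ynoate | COC(=O)C[C@@H](O[Si](C)(C)C(C)(C)C)C#C | intermediate
6 | dimethyl (4R)-4-[(tert-butyldimethylsilyl)oxy]hex-2-ynedioate | COC(=O)C[C@@H](O[Si](C)(C)C(C)(C)C)C#CC(=O)OC | intermediate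
7 | dimethyl (2E,4R)-4-[(tert-butyldimethylsilyl)oxy]-2-(tributylstannyl)hex-2-enedioate | COC(=O)C[C@@H](O[Si](C)(C)C(C)(C)C)/C=C(C(=O)OC)/[Sn](CCCC)(CCCC)CCCC | intermediate
8 | dimethyl (2E,4R)-4-[(tert-butyldimethylsilyl)oxy]-2-iodohex-2-enedioate | COC(=O)C[C@@H](O[Si](C)(C)C(C)(C)C)/C=C(C(=O)OC)/I | intermediate
9 | rac-2-hexadecyloxirane (1,2-epoxyoctadecane) | CCCCCCCCCCCCCCCCC1CO1 | starting material
10 | (2S)-2-hexadecyloxirane | CCCCCCCCCCCCCCCC[C@H]1CO1 | intermediate
11 | (4S)-icos-1-yn-4-ol | C#CC[C@@H](O)CCCCCCCCCCCCCCCC | intermediate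
12 | triethyl{[(4S)-icos-1-yn-4-yl]oxy}silane | C#CC[C@@H](O[Si](CC)(CC)CC)CCCCCCCCCCCCCCCC | intermediate
13 | methyl (5S)-5-[(triethylsilyl)oxy]henicos-2-ynoate | COC(=O)C#CC[C@@H](O[Si](CC)(CC)CC)CCCCCCCCCCCCCCCC | intermediate
14 | methyl (2E,5S)-2-(tributylstannyl)-5-[(triethylsilyl)oxy]henicos-2-enoate | CCCC[Sn](CCCC)(CCCC)\C(C(=O)OC)=C\C[C@@H](O[Si](CC)(CC)CC)CCCCCCCCCCCCCCCC | intermediate
15 | methyl (2E,5S)-2-iodo-5-[(triethylsilyl)oxy]henicos-2-enoate | I\C(C(=O)OC)=C\C[C@@H](O[Si](CC)(CC)CC)CCCCCCCCCCCCCCCC | intermediate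
16 | octadec-1-yne | C#CCCCCCCCCCCCCCCCC | starting material
17 | (E)-1,2-bis(4,4,5,5-tetramethyl-1,3,2-dioxaborolan-2-yl)octadec-1-ene (boryl groups cis) | CCCCCCCCCCCCCCCC/C(B1OC(C)(C)C(C)(C)O1)=C/B1OC(C)(C)C(C)(C)O1 | intermediate
18 | dimethyl (2Z,4R)-4-[(tert-butyldimethylsilyl)oxy]-2-[(1E)-2-(4,4,5,5-tetramethyl-1,3,2-dioxaborolan-2-yl)octadec-1-en-1-yl]hex-2-enedioate | COC(=O)C[C@@H](O[Si](C)(C)C(C)(C)C)/C=C(C(=O)OC)/C=C(CCCCCCCCCCCCCCCC)\B1OC(C)(C)C(C)(C)O1 | intermediate
19 | dimethyl (2Z,4R)-4-[(tert-butyldimethylsilyl)oxy]-2-[(1Z,3Z,6S)-2-hexadecyl-3-(methoxycarbonyl)-6-[(triethylsilyl)oxy]docosa-1,3-dien-1-yl]hex-2-enedioate (triene; C4 and C1 outward, C5 and C8 cis on C6=C7) | COC(=O)C[C@@H](O[Si](C)(C)C(C)(C)C)/C=C(C(=O)OC)/C=C(CCCCCCCCCCCCCCCC)\C(C(=O)OC)=C\C[C@@H](O[Si](CC)(CC)CC)CCCCCCCCCCCCCCCC | intermediate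
20 | dimethyl (5S,6R)-5-[(1R)-1-[(tert-butyldimethylsilyl)oxy]-3-methoxy-3-oxopropyl]-2-hexadecyl-6-[(2S)-2-[(triethylsilyl)oxy]octadecyl]cyclohexa-1,3-diene-1,4-dicarboxylate | CCCCCCCCCCCCCCCCC1=C(C(=O)OC)[C@H](C[C@@H](O[Si](CC)(CC)CC)CCCCCCCCCCCCCCCC)[C@H]([C@H](O[Si](C)(C)C(C)(C)C)CC(=O)OC)C(C(=O)OC)=C1 | intermediate
21 | dimethyl (5S,6R)-5-[(1R)-1-[(tert-butyldimethylsilyl)oxy]-3-methoxy-3-oxopropyl]-2-hexadecyl-6-[(2S)-2-hydroxyoctadecyl]cyclohexa-1,3-diene-1,4-dicarboxylate | CCCCCCCCCCCCCCCCC1=C(C(=O)OC)[C@H](C[C@@H](O)CCCCCCCCCCCCCCCC)[C@H]([C@H](O[Si](C)(C)C(C)(C)C)CC(=O)OC)C(C(=O)OC)=C1 | intermediate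
22 | dimethyl (1S,4R,5S,6R)-5-[(1R)-1-[(tert-butyldimethylsilyl)oxy]-3-methoxy-3-oxopropyl]-2-hexadecyl-6-[(2S)-2-hydroxyoctadecyl]cyclohex-2-ene-1,4-dicarboxylate | CCCCCCCCCCCCCCCCC1=C[C@@H](C(=O)OC)[C@@H]([C@H](O[Si](C)(C)C(C)(C)C)CC(=O)OC)[C@@H](C[C@@H](O)CCCCCCCCCCCCCCCC)[C@@H]1C(=O)OC | intermediate
23 | dimethyl (1S,4R,5S,6R)-2-hexadecyl-5-[(1R)-1-hydroxy-3-methoxy-3-oxopropyl]-6-[(2S)-2-hydroxyoctadecyl]cyclohex-2-ene-1,4-dicarboxylate | CCCCCCCCCCCCCCCCC1=C[C@@H](C(=O)OC)[C@@H]([C@H](O)CC(=O)OC)[C@@H](C[C@@H](O)CCCCCCCCCCCCCCCC)[C@@H]1C(=O)OC | intermediate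
24 | dimethyl (1S,4R,5S,6R)-2-hexadecyl-5-(3-methoxy-3-oxopropanoyl)-6-(2-oxooctadecyl)cyclohex-2-ene-1,4-dicarboxylate | CCCCCCCCCCCCCCCCC1=C[C@@H](C(=O)OC)[C@@H](C(=O)CC(=O)OC)[C@@H](CC(=O)CCCCCCCCCCCCCCCC)[C@@H]1C(=O)OC | intermediate
25 | trimethyl (4aR,5S,8R,8aS)-3,6-dihexadecyl-3-hydroxy-1-oxo-1,2,3,4,4a,5,8,8a-octahydronaphthalene-2,5,8-tricarboxylate (C2 and C3 unassigned) | CCCCCCCCCCCCCCCCC1=C[C@@H](C(=O)OC)[C@H]2C(=O)C(C(=O)OC)C(O)(CCCCCCCCCCCCCCCC)C[C@H]2[C@@H]1C(=O)OC | intermediate
26 | trimethyl (4aR,5S,8R,8aS)-3,6-dihexadecyl-1-oxo-1,4,4a,5,8,8a-hexahydronaphthalene-2,5,8-tricarboxylate | CCCCCCCCCCCCCCCCC1=C[C@@H](C(=O)OC)[C@H]2C(=O)C(C(=O)OC)=C(CCCCCCCCCCCCCCCC)C[C@H]2[C@@H]1C(=O)OC | target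

## Step count and risks

Total steps: 19. Longest linear sequence: 12 (steps 1–5 and 13–19, or steps 6–11 and 14–19).

**Step 15 (key step).** The most likely failure is poor or reversed facial selectivity, because the controlling stereocentre lies outside the forming ring and acts only through allylic strain. A lesser risk is alkene isomerisation before closure, which would leak into trans-fused product. The fallback sets out from 15 and returns at 21. Acidic cleavage of the silyl ether of 15 (HF·pyridine, then PPTS in benzene) lets the C3 hydroxyl close onto the cis ester to give (6S)-6-hexadecyl-3-iodo-5,6-dihydro-2H-pyran-2-one F1. Suzuki coupling of F1 with 18 under the conditions of step 14 gives the triene lactone F2, in which C4a=C5 is locked in the ring. Heating F2 gives the cyclohexadiene-fused lactone F3; the new bond should form trans to the ring hexadecyl group, as conjugate additions to such lactones do, and the 4S series is the matched one. K2CO3 in MeOH at 0 °C then opens the lactone to 21.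

**Step 17.** The most likely failure is protonation of C5 from the open face (by adventitious or relayed protons in place of the tethered hydroxyl), giving the C5 epimer; in-flask lactonisation of the samarium alkoxide is a second risk. The fallback sets out from 21 and returns at 22. SmI2 in THF/MeOH, with external protonation of both enolates from the open face, gives the C5 epimer F4. PPTS in hot toluene closes the cis-fused δ-lactone F5. Catalytic DBU epimerises the lactone α-carbon C5, which is more acidic than the acyclic ester carbon C8, to the trans-fused lactone F6, which lacks the 1,3-diaxial contact of F5. K2CO3 in MeOH opens F6 to 22.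

**Step 14.** The most likely failure is slow transmetalation with protodeboronation at the hindered, electron-poor internal boronate. The fallback sets out from 18 and returns at 19. N-Iodosuccinimide in MeCN exchanges boron for iodine with retention to give the dienyl iodide F7; Stille coupling of F7 with stannane 14 (Pd(PPh3)4, CuI, CsF, DMF) gives 19.

**Step 18.** The most likely failure is acyl transfer: the freed C1 hydroxyl closes onto the cis C8 ester with loss of methanol before it can be oxidised. The fallback sets out from 22 and returns at 24: CrO3/H2SO4 in acetone at 0 °C oxidises the C3 carbinol and converts the C1 silyl ether directly into the ketone, so no free γ-hydroxy ester accumulates. Crude 24 then enters the second stage of step 19; no new compound is made.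

## Further compounds

F1 | step 15 | (6S)-6-hexadecyl-3-iodo-5,6-dihydro-2H-pyran-2-one | CCCCCCCCCCCCCCCC[C@H]1CC=C(I)C(=O)O1
F2 | step 15 | dimethyl (2Z,4R)-4-[(tert-butyldimethylsilyl)oxy]-2-{(1Z)-2-[(6S)-6-hexadecyl-2-oxo-5,6-dihydro-2H-pyran-3-yl]octadec-1-en-1-yl}hex-2-enedioate | COC(=O)C[C@@H](O[Si](C)(C)C(C)(C)C)/C=C(C(=O)OC)/C=C(CCCCCCCCCCCCCCCC)\C1=CC[C@H](CCCCCCCCCCCCCCCC)OC1=O
F3 | step 15 | δ-lactone of 21 (C3 oxygen acylated by the C5 carboxyl, fused to the cyclohexadiene) | CCCCCCCCCCCCCCCCC1=C2C(=O)O[C@@H](CCCCCCCCCCCCCCCC)C[C@@H]2[C@H]([C@H](O[Si](C)(C)C(C)(C)C)CC(=O)OC)C(C(=O)OC)=C1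
F4 | step 17 | dimethyl (1R,4R,5S,6R)-5-[(1R)-1-[(tert-butyldimethylsilyl)oxy]-3-methoxy-3-oxopropyl]-2-hexadecyl-6-[(2S)-2-hydroxyoctadecyl]cyclohex-2-ene-1,4-dicarboxylate (C5 epimer of 22) | CCCCCCCCCCCCCCCCC1=C[C@@H](C(=O)OC)[C@@H]([C@H](O[Si](C)(C)C(C)(C)C)CC(=O)OC)[C@@H](C[C@@H](O)CCCCCCCCCCCCCCCC)[C@H]1C(=O)OC
F5 | step 17 | cis-fused δ-lactone of F4 (C3 oxygen acylated by the C5 carboxyl) | CCCCCCCCCCCCCCCCC1=C[C@@H](C(=O)OC)[C@@H]([C@H](O[Si](C)(C)C(C)(C)C)CC(=O)OC)[C@H]2C[C@H](CCCCCCCCCCCCCCCC)OC(=O)[C@@H]12
F6 | step 17 | trans-fused δ-lactone of 22 (C5 epimer of F5) | CCCCCCCCCCCCCCCCC1=C[C@@H](C(=O)OC)[C@@H]([C@H](O[Si](C)(C)C(C)(C)C)CC(=O)OC)[C@H]2C[C@H](CCCCCCCCCCCCCCCC)OC(=O)[C@H]12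
F7 | step 14 | dimethyl (2Z,4R)-4-[(tert-butyldimethylsilyl)oxy]-2-[(1Z)-2-iodooctadec-1-en-1-yl]hex-2-enedioate | COC(=O)C[C@@H](O[Si](C)(C)C(C)(C)C)/C=C(C(=O)OC)/C=C(CCCCCCCCCCCCCCCC)\I
F0 | step 18 | none | none
A1 | alternative 1 | trimethyl 3,6-dihexadecyl-1-oxo-1,2,3,4,4a,5,8,8a-octahydronaphthalene-2,5,8-tricarboxylate (2,3-dihydro form of 26) | CCCCCCCCCCCCCCCCC1=C[C@@H](C(=O)OC)[C@H]2C(=O)[C@H](C(=O)OC)[C@H](CCCCCCCCCCCCCCCC)C[C@H]2[C@@H]1C(=O)OC
A2 | alternative 1 | N-acyloxyphthalimide of the C4 carboxylic acid, ring-A dienoate with the keto ester chain on C8a | CCCCCCCCCCCCCCCCC1=C[C@@H](C(=O)OC)[C@H](C=C1C(=O)OC)C(=O)[C@H](C(=O)OC)[C@H](CCCCCCCCCCCCCCCC)CC(=O)ON2C(=O)c3ccccc3C2=O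
A3 | alternative 2 | cis-fused bicycle with C1 silyl ether and C2=C3, lacking the C2 ester | CCCCCCCCCCCCCCCCC1=C[C@@H](C(=O)OC)[C@H]2[C@H](O[Si](C)(C)C(C)(C)C)C=C(CCCCCCCCCCCCCCCC)C[C@H]2[C@@H]1C(=O)OC
A4 | alternative 2 | tethered bis-enoate (C8a=C8 and C4a=C5 enoates joined through C1–C2=C3–C4) | COC(=O)/C=C/[C@H](O[Si](C)(C)C(C)(C)C)/C=C(CCCCCCCCCCCCCCCC)\C/C=C/C(=O)OC
A5 | alternative 3 | ring-A enone with C8 ketone, C5 ester and silyloxymethyl on C4a | CCCCCCCCCCCCCCCCC1=CC(=O)C[C@@H](CO[Si](C)(C)C(C)(C)C)[C@@H]1C(=O)OC
A6 | alternative 3 | (E)-5-[(tert-butyldimethylsilyl)oxy]pent-3-en-2-one | CC(=O)/C=C/CO[Si](C)(C)C(C)(C)C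
A7 | alternative 3 | methyl 3-oxononadecanoate | COC(=O)CC(=O)CCCCCCCCCCCCCCCC
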